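The route disconnects ring B at two bonds at once: C3–C3a and the C–O bond of the hydroxymethyl group. The feature exploited is that C3 carries both ring A carbon C3a and an exocyclic CH2–O unit, the two ends of a former vinyl group. In one operation an aryl radical at C3a closes ring B by 5-exo addition to the inner vinyl carbon, sets C3 trans to the existing C2 centre, and air oxygenates the exocyclic primary radical. The precursor is an (S)-1-arylallyl aryl ether with iodine ortho to the ether oxygen on ring A, assembled by iridium-catalysed asymmetric allylic etherification.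

Key step: step 8

Remark on lettering: ring A is the benzo ring of the dihydrobenzofuran (C3a to C7a), ring B the dihydrofuran ring (O1, C2, C3, C3a, C7a), ring C the guaiacyl ring on C2.

Remark on the target: it is taken as the free hydrogen sulfate as drawn; the sulfate is carried as its sodium salt and protonated only in the last operation.

Step 1
Reactants: 1 eugenol (4-allyl-2-methoxyphenol)
Product: 3 dihydroconiferyl alcohol (4-(3-hydroxypropyl)-2-methoxyphenol), via bis-boryl adduct 2 (not isolated)
Conditions: 9-BBN (9-borabicyclo[3.3.1]nonane, 2.2 equiv), THF, 0 °C to rt; then aq. NaOH, 30% H2O2, 0 °C to rt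
Reagents that add atoms: hydrogen peroxide, OO
Why: Hydroboration–oxidation: the bulky borane places boron on the terminal carbon of the allyl group (a second equivalent is consumed by the phenol O–H), and alkaline H2O2 replaces boron by OH and frees the phenol.

Step 2
Reactants: 3 dihydroconiferyl alcohol
Product: 4 4-[3-(tert-butyldimethylsilyloxy)propyl]-2-methoxyphenol
Conditions: TBSCl (1.05 equiv), imidazole, CH2Cl2, 0 °C
Reagents that add atoms: tert-butyldimethylsilyl chloride, CC(C)(C)[Si](C)(C)Cl
Why: Silyl ether formation under imidazole is expected to take the unhindered primary alcohol in preference to the less nucleophilic, hydrogen-bonded guaiacol OH when one equivalent of silyl chloride is used cold.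

Step 3
Reactants: 4 4-[3-(tert-butyldimethylsilyloxy)propyl]-2-methoxyphenol
Product: 5 4-[3-(tert-butyldimethylsilyloxy)propyl]-2-iodo-6-methoxyphenol
Conditions: I2 (1.05 equiv), NaHCO3, THF/H2O, 0 °C to rt
Reagents that add atoms: iodine, II
Why: Electrophilic aromatic iodination through the phenoxide, which directs to the only free position ortho to oxygen (para is blocked by the side chain), under buffered conditions that leave the silyl ether intact.

Step 4
Reactants: 6 4-(benzyloxy)-3-methoxybenzaldehyde (O-benzylvanillin)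
Product: 7 ethyl (E)-3-[4-(benzyloxy)-3-methoxyphenyl]prop-2-enoate
Conditions: Ph3P=CHCO2Et (1.1 equiv), toluene, 80 °C
Reagents that add atoms: ethyl (triphenylphosphoranylidene)acetate, CCOC(=O)C=P(c1ccccc1)(c1ccccc1)c1ccccc1
Why: Wittig olefination with a stabilised ylide, which should give the E-cinnamate predominantly.

Step 5
Reactants: 7 ethyl (E)-3-[4-(benzyloxy)-3-methoxyphenyl]prop-2-enoate
Product: 8 (E)-3-[4-(benzyloxy)-3-methoxyphenyl]prop-2-en-1-ol
Conditions: i-Bu2AlH (2.3 equiv), CH2Cl2, −78 °C to 0 °C; aq. KNaC4H4O6 work-up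
Reagents that add atoms: none
Why: 1,2-Reduction of the unsaturated ester by the aluminium hydride at low temperature gives the allylic alcohol without touching the alkene or the benzyl ether.

Step 6
Reactants: 8 (E)-3-[4-(benzyloxy)-3-methoxyphenyl]prop-2-en-1-ol
Product: 9 (E)-3-[4-(benzyloxy)-3-methoxyphenyl]prop-2-en-1-yl methyl carbonate
Conditions: ClCO2Me, pyridine, CH2Cl2, 0 °C
Reagents that add atoms: methyl chloroformate, COC(=O)Cl
Why: O-Acylation of the primary allylic alcohol with a chloroformate gives the linear carbonate that serves as leaving group in the iridium chemistry.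

Step 7
Reactants: 5 4-[3-(tert-butyldimethylsilyloxy)propyl]-2-iodo-6-methoxyphenol; 9 (E)-3-[4-(benzyloxy)-3-methoxyphenyl]prop-2-en-1-yl methyl carbonate
Product: 11 (S)-1-[4-(benzyloxy)-3-methoxyphenyl]allyl 4-[3-(tert-butyldimethylsilyloxy)propyl]-2-iodo-6-methoxyphenyl ether, via lithium phenoxide 10 (not isolated)
Conditions: 5 (1.5 equiv), LiN(SiMe3)2 (1.5 equiv), THF, 0 °C; then 9 (1.0 equiv), [Ir(cod)Cl]2 (2 mol %), (Sa,Sc,Sc)-N,N-bis(1-phenylethyl)dinaphtho[2,1-d:1′,2′-f][1,3,2]dioxaphosphepin-4-amine (4 mol %; catalyst pre-activated with n-PrNH2, volatiles removed), THF, rt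
Reagents that add atoms: none
Why: Iridium-catalysed asymmetric allylic etherification: the cyclometalated iridium–phosphoramidite ionises the linear carbonate and the aryloxide attacks the aryl-substituted allyl terminus on the face away from the metal, so the branched ether should form with C2 set by the ligand; the (Sa,Sc,Sc) antipode is chosen for the (S)-ether and, as both antipodes are available, the sense of induction should be confirmed on the first run.

Step 8
Reactants: 11 (S)-1-[4-(benzyloxy)-3-methoxyphenyl]allyl 4-[3-(tert-butyldimethylsilyloxy)propyl]-2-iodo-6-methoxyphenyl ether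
Product: 13 [(2S,3R)-2-[4-(benzyloxy)-3-methoxyphenyl]-5-[3-(tert-butyldimethylsilyloxy)propyl]-7-methoxy-2,3-dihydrobenzofuran-3-yl]methanol, via hydroperoxide 12 (not isolated)
Conditions: Bu3SnH (2.5 equiv, syringe pump), Et3B (0.1 equiv), dry air sparge, toluene (0.01 M), 0 °C to rt; then PPh3 (1.5 equiv), rt
Reagents that add atoms: dioxygen (air), O=O
Why: A tributylstannyl radical abstracts iodine from 11, the C3a aryl radical adds to the inner vinyl carbon, the exocyclic primary radical is captured by O2, the peroxyl radical takes hydrogen from Bu3SnH to give hydroperoxide 12 and carry the chain, and PPh3 reduces 12 to 13. The closest known reaction type is the aerobic tin hydride (oxygenative) radical cyclisation of ortho-iodophenyl allyl ethers to 3-hydroxymethyl-2,3-dihydrobenzofurans. Ring B closes in the 5-exo-trig mode, forming C3–C3a. The new C3 centre is controlled by the existing C2 centre: in the envelope-like transition state the C2 aryl group sits pseudo-equatorial and the vinyl CH2 terminus turns away from it, so the hydroxymethyl group should end up trans to the aryl group (2S,3R). The step needs the right order of radical capture (ring closure before the aryl radical meets O2 or Bu3SnH, then oxygenation before hydrogen transfer), which the very fast intramolecular addition, high dilution, slow hydride addition and air saturation should secure, while attack of the aryl radical on ring C and neophyl-type ring expansion of the primary radical are much slower. The only transfer of the C2 hydrogen open to the aryl radical would be a 1,4-shift through a strained five-membered transition state, so C2 should keep its configuration.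

Step 9
Reactants: 13 [(2S,3R)-2-[4-(benzyloxy)-3-methoxyphenyl]-5-[3-(tert-butyldimethylsilyloxy)propyl]-7-methoxy-2,3-dihydrobenzofuran-3-yl]methanol
Product: 14 (2S,3R)-2-[4-(benzyloxy)-3-methoxyphenyl]-3-(benzyloxymethyl)-5-[3-(tert-butyldimethylsilyloxy)propyl]-7-methoxy-2,3-dihydrobenzofuran
Conditions: NaH, BnBr, Bu4NI (cat.), THF/DMF, 0 °C to rt
Reagents that add atoms: benzyl bromide, BrCc1ccccc1
Why: Williamson etherification of the only free hydroxyl group; the silyl and aryl ethers are inert to NaH and neither stereocentre carries an acidic hydrogen.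

Step 10
Reactants: 14 (2S,3R)-2-[4-(benzyloxy)-3-methoxyphenyl]-3-(benzyloxymethyl)-5-[3-(tert-butyldimethylsilyloxy)propyl]-7-methoxy-2,3-dihydrobenzofuran
Product: 15 3-[(2S,3R)-2-[4-(benzyloxy)-3-methoxyphenyl]-3-(benzyloxymethyl)-7-methoxy-2,3-dihydrobenzofuran-5-yl]propan-1-ol
Conditions: Bu4NF, THF, 0 °C to rt
Reagents that add atoms: none
Why: Fluoride-mediated cleavage of the primary silyl ether, driven by the strong Si–F bond, leaves both benzyl ethers and ring B untouched.

Step 11
Reactants: 15 3-[(2S,3R)-2-[4-(benzyloxy)-3-methoxyphenyl]-3-(benzyloxymethyl)-7-methoxy-2,3-dihydrobenzofuran-5-yl]propan-1-ol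
Product: 17 sodium 3-[(2S,3R)-2-[4-(benzyloxy)-3-methoxyphenyl]-3-(benzyloxymethyl)-7-methoxy-2,3-dihydrobenzofuran-5-yl]propyl sulfate, via pyridinium sulfate 16 (not isolated)
Conditions: SO3·pyridine (3 equiv), DMF, rt; then aq. NaHCO3
Reagents that add atoms: sulfur trioxide–pyridine complex, O=S(=O)([O-])[n+]1ccccc1; sodium hydrogen carbonate, [Na+].OC([O-])=O
Why: O-Sulfation of the single free primary alcohol with the mild SO3–amine complex, followed by bicarbonate exchange to the stable sodium salt.

Step 12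
Reactants: 17 sodium 3-[(2S,3R)-2-[4-(benzyloxy)-3-methoxyphenyl]-3-(benzyloxymethyl)-7-methoxy-2,3-dihydrobenzofuran-5-yl]propyl sulfate
Product: 19 3-[(2S,3R)-2-(4-hydroxy-3-methoxyphenyl)-3-(hydroxymethyl)-7-methoxy-2,3-dihydrobenzofuran-5-yl]propyl hydrogen sulfate, via sodium salt 18 (not isolated)
Conditions: H2 (1 atm), 10% Pd/C, MeOH, rt; filter; then 1 M HCl (1.0 equiv), 0 °C; C18 desalting, lyophilise
Reagents that add atoms: none
Why: Catalytic hydrogenolysis removes the aryl and the alkyl benzyl ether as toluene under neutral conditions that spare the sulfate monoester, and one equivalent of strong acid then converts the sodium salt into the hydrogen sulfate drawn for the target.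

Compound list

1 | eugenol (4-allyl-2-methoxyphenol) | C=CCc1ccc(O)c(OC)c1 | starting material
2 | 9-{3-[4-(9-borabicyclo[3.3.1]nonan-9-yloxy)-3-methoxyphenyl]propyl}-9-borabicyclo[3.3.1]nonane (bis-boryl adduct) | COc1cc(CCCB2C3CCCC2CCC3)ccc1OB1C2CCCC1CCC2 | intermediate
3 | dihydroconiferyl alcohol, 4-(3-hydroxypropyl)-2-methoxyphenol | COc1cc(CCCO)ccc1O | intermediate
4 | 4-[3-(tert-butyldimethylsilyloxy)propyl]-2-methoxyphenol | COc1cc(CCCO[Si](C)(C)C(C)(C)C)ccc1O | intermediate
5 | 4-[3-(tert-butyldimethylsilyloxy)propyl]-2-iodo-6-methoxyphenol | COc1cc(CCCO[Si](C)(C)C(C)(C)C)cc(I)c1O | intermediate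
6 | 4-(benzyloxy)-3-methoxybenzaldehyde | COc1cc(C=O)ccc1OCc1ccccc1 | starting material
7 | ethyl (E)-3-[4-(benzyloxy)-3-methoxyphenyl]prop-2-enoate | CCOC(=O)/C=C/c1ccc(OCc2ccccc2)c(OC)c1 | intermediate
8 | (E)-3-[4-(benzyloxy)-3-methoxyphenyl]prop-2-en-1-ol | OC/C=C/c1ccc(OCc2ccccc2)c(OC)c1 | intermediate
9 | (E)-3-[4-(benzyloxy)-3-methoxyphenyl]prop-2-en-1-yl methyl carbonate | COC(=O)OC/C=C/c1ccc(OCc2ccccc2)c(OC)c1 | intermediate
10 | lithium 4-[3-(tert-butyldimethylsilyloxy)propyl]-2-iodo-6-methoxyphenoxide | COc1cc(CCCO[Si](C)(C)C(C)(C)C)cc(I)c1[O-].[Li+] | intermediate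
11 | (S)-1-[4-(benzyloxy)-3-methoxyphenyl]allyl 4-[3-(tert-butyldimethylsilyloxy)propyl]-2-iodo-6-methoxyphenyl ether | COc1cc([C@H](C=C)Oc2c(OC)cc(CCCO[Si](C)(C)C(C)(C)C)cc2I)ccc1OCc1ccccc1 | intermediate
12 | [(2S,3R)-2-[4-(benzyloxy)-3-methoxyphenyl]-5-[3-(tert-butyldimethylsilyloxy)propyl]-7-methoxy-2,3-dihydrobenzofuran-3-yl]methyl hydroperoxide | COc1cc([C@H]2Oc3c(OC)cc(CCCO[Si](C)(C)C(C)(C)C)cc3[C@@H]2COO)ccc1OCc1ccccc1 | intermediate
13 | [(2S,3R)-2-[4-(benzyloxy)-3-methoxyphenyl]-5-[3-(tert-butyldimethylsilyloxy)propyl]-7-methoxy-2,3-dihydrobenzofuran-3-yl]methanol | COc1cc([C@H]2Oc3c(OC)cc(CCCO[Si](C)(C)C(C)(C)C)cc3[C@@H]2CO)ccc1OCc1ccccc1 | intermediate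
14 | (2S,3R)-2-[4-(benzyloxy)-3-methoxyphenyl]-3-(benzyloxymethyl)-5-[3-(tert-butyldimethylsilyloxy)propyl]-7-methoxy-2,3-dihydrobenzofuran | COc1cc([C@H]2Oc3c(OC)cc(CCCO[Si](C)(C)C(C)(C)C)cc3[C@@H]2COCc2ccccc2)ccc1OCc1ccccc1 | intermediate
15 | 3-[(2S,3R)-2-[4-(benzyloxy)-3-methoxyphenyl]-3-(benzyloxymethyl)-7-methoxy-2,3-dihydrobenzofuran-5-yl]propan-1-ol | COc1cc([C@H]2Oc3c(OC)cc(CCCO)cc3[C@@H]2COCc2ccccc2)ccc1OCc1ccccc1 | intermediate
16 | pyridinium 3-[(2S,3R)-2-[4-(benzyloxy)-3-methoxyphenyl]-3-(benzyloxymethyl)-7-methoxy-2,3-dihydrobenzofuran-5-yl]propyl sulfate | COc1cc([C@H]2Oc3c(OC)cc(CCCOS(=O)(=O)[O-])cc3[C@@H]2COCc2ccccc2)ccc1OCc1ccccc1.c1cc[nH+]cc1 | intermediate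
17 | sodium 3-[(2S,3R)-2-[4-(benzyloxy)-3-methoxyphenyl]-3-(benzyloxymethyl)-7-methoxy-2,3-dihydrobenzofuran-5-yl]propyl sulfate | COc1cc([C@H]2Oc3c(OC)cc(CCCOS(=O)(=O)[O-])cc3[C@@H]2COCc2ccccc2)ccc1OCc1ccccc1.[Na+] | intermediate
18 | sodium 3-[(2S,3R)-2-(4-hydroxy-3-methoxyphenyl)-3-(hydroxymethyl)-7-methoxy-2,3-dihydrobenzofuran-5-yl]propyl sulfate | COc1cc([C@H]2Oc3c(OC)cc(CCCOS(=O)(=O)[O-])cc3[C@@H]2CO)ccc1O.[Na+] | intermediate
19 | 3-[(2S,3R)-2-(4-hydroxy-3-methoxyphenyl)-3-(hydroxymethyl)-7-methoxy-2,3-dihydrobenzofuran-5-yl]propyl hydrogen sulfate | COc1cc([C@H]2Oc3c(OC)cc(CCCOS(=O)(=O)O)cc3[C@@H]2CO)ccc1O | target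

Total step count: 12. Longest linear sequence: 9 steps (steps 1–3 and 7–12; the branch through steps 4–6 and 7–12 is equally long).

Steps most likely to fail

Step 8. The radicals may be captured in the wrong order: the primary radical may take hydrogen from Bu3SnH before it is oxygenated, or the aryl radical may meet O2 before ring closure. Peroxyl radicals may also start autoxidation at the benzylic ether positions, and the trans preference at C3 may be incomplete. The fallback replaces dioxygen by a persistent nitroxide trap. Setting out from 11, Bu3SnH and TEMPO (benzene, 70 °C), a known aryl radical 5-exo cyclisation with nitroxide capture, would give the 2,2,6,6-tetramethylpiperidin-1-yl ether of 13 F1. Zn dust in AcOH/THF at 40 °C (no added water, to spare the primary silyl ether) would then cleave the N–O bond and return to the route at 13.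

Step 7. Enantiopurity and branched connectivity may be lost through reversible ionisation of the electron-rich ether under the catalyst, made worse by slow attack of the doubly ortho-substituted phenoxide. The fallback gives up catalyst control for a resolution at the first compound with a handle. Setting out from 5 and 9, the etherification would be run with the racemic ligand to give the racemic ether F2, which the conditions of step 8 would turn into the racemic trans alcohol F3. Acylation with (1S,4R)-camphanoyl chloride (pyridine, DMAP, CH2Cl2) would give two diastereomeric esters, to be separated by crystallisation or chromatography. Methanolysis (K2CO3, MeOH) of the (2S,3R) camphanate F4 would come back to the route at 13.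

Step 12. Ring B may be opened by hydrogenolysis at the benzylic C2–O1 bond while the slower primary alkyl benzyl ether is still being cleaved, and the sulfate may be lost on protonation. The fallback protects the C3 hydroxymethyl group as an ester so that hydrogen only has to remove the fast-cleaving aryl benzyl ether. Setting out from 13, Ac2O/pyridine would give the acetate F5, Bu4NF buffered with AcOH (THF) the primary alcohol F6, and SO3·pyridine in DMF followed by aq. NaHCO3 the sodium sulfate F7. A short hydrogenolysis (H2, 10% Pd/C, MeOH) would give the phenol F8, and catalytic NaOMe in MeOH would remove the acetate to come back to the route at 18, which is protonated as in step 12.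

Further compounds

F1 | step 8 | 1-{[(2S,3R)-2-[4-(benzyloxy)-3-methoxyphenyl]-5-[3-(tert-butyldimethylsilyloxy)propyl]-7-methoxy-2,3-dihydrobenzofuran-3-yl]methoxy}-2,2,6,6-tetramethylpiperidine | COc1cc([C@H]2Oc3c(OC)cc(CCCO[Si](C)(C)C(C)(C)C)cc3[C@@H]2CON2C(C)(C)CCCC2(C)C)ccc1OCc1ccccc1
F2 | step 7 | racemic 1-[4-(benzyloxy)-3-methoxyphenyl]allyl 4-[3-(tert-butyldimethylsilyloxy)propyl]-2-iodo-6-methoxyphenyl ether | COc1cc(C(C=C)Oc2c(OC)cc(CCCO[Si](C)(C)C(C)(C)C)cc2I)ccc1OCc1ccccc1
F3 | step 7 | racemic trans-[2-[4-(benzyloxy)-3-methoxyphenyl]-5-[3-(tert-butyldimethylsilyloxy)propyl]-7-methoxy-2,3-dihydrobenzofuran-3-yl]methanol (racemate, relative configuration trans) | COc1cc(C2Oc3c(OC)cc(CCCO[Si](C)(C)C(C)(C)C)cc3C2CO)ccc1OCc1ccccc1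
F4 | step 7 | [(2S,3R)-2-[4-(benzyloxy)-3-methoxyphenyl]-5-[3-(tert-butyldimethylsilyloxy)propyl]-7-methoxy-2,3-dihydrobenzofuran-3-yl]methyl (1S,4R)-4,7,7-trimethyl-3-oxo-2-oxabicyclo[2.2.1]heptane-1-carboxylate | COc1cc([C@H]2Oc3c(OC)cc(CCCO[Si](C)(C)C(C)(C)C)cc3[C@@H]2COC(=O)[C@@]23CC[C@@](C)(C(=O)O2)C3(C)C)ccc1OCc1ccccc1
F5 | step 12 | [(2S,3R)-2-[4-(benzyloxy)-3-methoxyphenyl]-5-[3-(tert-butyldimethylsilyloxy)propyl]-7-methoxy-2,3-dihydrobenzofuran-3-yl]methyl acetate | COc1cc([C@H]2Oc3c(OC)cc(CCCO[Si](C)(C)C(C)(C)C)cc3[C@@H]2COC(C)=O)ccc1OCc1ccccc1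
F6 | step 12 | [(2S,3R)-2-[4-(benzyloxy)-3-methoxyphenyl]-5-(3-hydroxypropyl)-7-methoxy-2,3-dihydrobenzofuran-3-yl]methyl acetate | COc1cc([C@H]2Oc3c(OC)cc(CCCO)cc3[C@@H]2COC(C)=O)ccc1OCc1ccccc1
F7 | step 12 | sodium 3-[(2S,3R)-3-(acetoxymethyl)-2-[4-(benzyloxy)-3-methoxyphenyl]-7-methoxy-2,3-dihydrobenzofuran-5-yl]propyl sulfate | COc1cc([C@H]2Oc3c(OC)cc(CCCOS(=O)(=O)[O-])cc3[C@@H]2COC(C)=O)ccc1OCc1ccccc1.[Na+]
F8 | step 12 | sodium 3-[(2S,3R)-3-(acetoxymethyl)-2-(4-hydroxy-3-methoxyphenyl)-7-methoxy-2,3-dihydrobenzofuran-5-yl]propyl sulfate | COc1cc([C@H]2Oc3c(OC)cc(CCCOS(=O)(=O)[O-])cc3[C@@H]2COC(C)=O)ccc1O.[Na+]
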